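## Retrosynthetic overview
1. C11–C12 cut: target ⇒ 9α,11-spiro-epoxide of the bicyclic core + 4-(bromomethyl)butenolide. The lactone ring is bought and attached last.
2. Epoxide ⇒ 9(11)-methylidene decalin, with oxygen delivered from the α face. The 3β-OAc, the C4 gem-dimethyl group and 5α-H ⇒ Δ4-3-ketone by reductive methylation.
3. Key step: six-membered ring B ⇒ the cyclopentanone of a hydrindenedione, by insertion of CH–CH3 (C8 + C17) with a 1,2-shift of C7.
4. Hydrindenedione ⇒ 2-methylcyclopentane-1,3-dione + ethyl vinyl ketone. An amino-acid-catalysed annulation sets C10.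
5. Ring order: five-membered precursor of ring B (bought) → ring A → ring B by five-to-six expansion → butenolide joined.

Assumption: bicyclic compounds carry drimane/labdane numbering, α means the face opposite the C10 methyl group, and 4-(bromomethyl)furan-2(5H)-one and N-ethyl-N-nitrosourea are taken as catalogue chemicals.

## Route

Step 1
Reactants: 1 2-methylcyclopentane-1,3-dione; 2 pent-1-en-3-one (ethyl vinyl ketone)
Product: 4 (7aS)-4,7a-dimethyl-2,3,7,7a-tetrahydro-1H-indene-1,5(6H)-dione, via triketone 3 (not isolated)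
Conditions: 2 (1.3 equiv), AcOH (cat.), H2O, 70 °C; evaporate; L-phenylalanine (0.3 equiv), (1S)-(+)-camphor-10-sulfonic acid (0.15 equiv), DMF, 30 → 70 °C; recrystallise (Et2O/hexane)
Reagents that add atoms: none
Why: Michael addition followed by the Hajos–Parrish–Eder–Sauer–Wiechert variant of the Robinson annulation, in which the L-phenylalanine enamine of the side-chain ketone attacks one of the two enantiotopic ring carbonyls and so sets C10 as S (β-methyl), and one recrystallisation brings the material to a single enantiomer.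

Step 2 (key step)
Reactants: 4 (7aS)-4,7a-dimethyl-2,3,7,7a-tetrahydro-1H-indene-1,5(6H)-dione
Product: 6 (2R,8aS)-2,5,8a-trimethyl-3,4,8,8a-tetrahydronaphthalene-1,6(2H,7H)-dione, via 8β-methyl epimer 5 (not isolated)
Conditions: CH3CHN2 (1.5 equiv, dried Et2O solution made beforehand from N-ethyl-N-nitrosourea and aq KOH, 0 °C), Sc(OTf)3 (10 mol%), CH2Cl2/toluene, −78 → −20 °C; then DBU (0.5 equiv), toluene, 60 °C
Reagents that add atoms: diazoethane, CC=[N+]=[N-]
Why: Lewis-acid-catalysed diazoalkane–ketone homologation (Büchner–Curtius–Schlotterbeck ring expansion, a Tiffeneau–Demjanov-type 1,2-shift) in which diazoethane adds only to the non-conjugated cyclopentanone (the enone C=C is tetrasubstituted and inert), the less substituted C7 methylene migrates as N2 leaves so that the carbonyl stays next to C10, the hindered product does not react again, and DBU equilibrates 5 into the equatorial 8α-methyl ketone 6, which avoids the 1,3-diaxial clash with the C10 methyl.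

Step 3
Reactants: 6 (2R,8aS)-2,5,8a-trimethyl-3,4,8,8a-tetrahydronaphthalene-1,6(2H,7H)-dione
Product: 9 4,8α,10β-trimethyl-9-methylideneoctal-4-en-3-one, via lithium dienolate 7 (not isolated), via β-hydroxysilane 8 (not isolated)
Conditions: LiN(iPr)2 (1.1 equiv), THF, −78 °C; Me3SiCH2Li (2 equiv), −78 → 0 °C; then aq HF, MeCN, rt
Reagents that add atoms: (trimethylsilyl)methyllithium, [Li]C[Si](C)(C)C
Why: Peterson olefination under enolate masking, in which kinetic deprotonation at the unhindered C2 turns the more accessible enone into an unreactive cross-conjugated dienolate, the small Me3SiCH2Li can then add only to the hindered C9 ketone (from the α face, of no consequence), and HF re-protonates C2 to restore the enone and eliminates the β-hydroxysilane to the 9(11)-methylidene group without touching C8 or C10.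

Step 4
Reactants: 9 4,8α,10β-trimethyl-9-methylideneoctal-4-en-3-one
Product: 11 5α,8βH-drim-9(11)-en-3-one, via lithium enolate 10 (not isolated)
Conditions: Li (2.2 equiv), NH3(l)/THF, t-BuOH (1.0 equiv), −78 °C; MeI (5 equiv), −78 → −33 °C; H2O
Reagents that add atoms: iodomethane, CI
Why: Stork-type dissolving-metal reductive alkylation, in which two-electron reduction of the enone and axial protonation of C5 from the α face give the trans-fused (5α-H) enolate 10 regiospecifically, MeI alkylates it at C4 before it can equilibrate and so completes the gem-dimethyl group, and the isolated 1,1-disubstituted alkene is not reduced (with C9 no longer a carbonyl, no cyclopropanol can form).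

Step 5
Reactants: 11 5α,8βH-drim-9(11)-en-3-one
Product: 13 5α,8βH-drim-9(11)-en-3β-yl acetate, via 3β-alcohol 12 (not isolated)
Conditions: LiAlH4 (0.5 equiv), THF, −20 → 0 °C; then Ac2O (6 equiv), pyridine, DMAP (0.2 equiv), 0 °C → rt
Reagents that add atoms: acetic anhydride, CC(=O)OC(C)=O
Why: Hydride reduction followed by acylation of the alkoxide in the same flask, in which LiAlH4 attacks C3 along the axial α trajectory because the β face is screened by the axial 4β- and 10β-methyl groups, which gives the equatorial 3β-alkoxide that Ac2O/DMAP converts into the acetate.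

Step 6
Reactants: 13 5α,8βH-drim-9(11)-en-3β-yl acetate
Product: 14 9α,11-epoxy-5α,8βH-driman-3β-yl acetate
Conditions: mCPBA (1.2 equiv), CH2Cl2, 0 °C
Reagents that add atoms: 3-chloroperoxybenzoic acid, O=C(OO)c1cccc(Cl)c1
Why: Prilezhaev epoxidation, in which the peracid reaches the only alkene from the α face, anti to the axial C10 methyl on the neighbouring carbon that covers the β face, so that oxygen ends up 9α (axial) and C11 9β (equatorial), the C9 configuration of the target.

Step 7
Reactants: 14 9α,11-epoxy-5α,8βH-driman-3β-yl acetate; 15 4-(bromomethyl)furan-2(5H)-one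
Product: 17 3β-acetoxy-9α-hydroxy-8βH-labd-13-en-16,15-olide, via iodohydrin 16 (not isolated)
Conditions: NiBr2(dme) (10 mol%), 4,4′-di-tert-butyl-2,2′-bipyridine (12 mol%), NaI (0.5 equiv), Et3N·HCl (1.1 equiv), Mn powder (3 equiv), DMPU, 25 °C; 15 (2 equiv) by syringe pump over 6 h
Reagents that add atoms: none
Why: Proposed new method: an iodide-relayed, nickel-catalysed reductive cross-electrophile coupling of an epoxide with an allylic bromide, which forms the C11–C12 bond and joins the two fragments; iodide with Et3N·HCl opens the spiro-epoxide by SN2 attack at the C11 methylene and leaves the 9α C–O bond untouched, zerovalent nickel adds oxidatively to 15 to give an η3-allyl complex of divalent nickel, Mn reduces this to monovalent nickel, which abstracts iodine from 16, the C11 radical is captured to give trivalent nickel, and reductive elimination at the unsubstituted CH2 terminus keeps the butenolide conjugated; the closest known reaction types are the nickel/iodide-cocatalysed reductive opening of terminal epoxides with aryl halides and the nickel-catalysed reductive allylation of alkyl halides, but to my knowledge an epoxide has not been joined to an allylic halide in this way, nor has an allyl partner that carries a butenolide been used.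

## Compound list
1 | 2-methylcyclopentane-1,3-dione | CC1C(=O)CCC1=O | starting material
2 | pent-1-en-3-one (ethyl vinyl ketone) | CCC(=O)C=C | starting material
3 | 2-methyl-2-(3-oxopentyl)cyclopentane-1,3-dione | CCC(=O)CCC1(C)C(=O)CCC1=O | intermediate
4 | (7aS)-4,7a-dimethyl-2,3,7,7a-tetrahydro-1H-indene-1,5(6H)-dione | O=C1CC[C@@]2(C)C(=C1C)CCC2=O | intermediate
5 | 8β-methyl epimer of 6 | O=C1CC[C@@]2(C)C(=C1C)CC[C@H](C)C2=O | intermediate
6 | (2R,8aS)-2,5,8a-trimethyl-3,4,8,8a-tetrahydronaphthalene-1,6(2H,7H)-dione (4,8α,10β-trimethyloctal-4-ene-3,9-dione) | O=C1CC[C@@]2(C)C(=C1C)CC[C@@H](C)C2=O | intermediate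
7 | lithium 2,4-dien-3-olate of 6 (C9 ketone free) | [Li+].[O-]C1=CC[C@@]2(C)C(=C1C)CC[C@@H](C)C2=O | intermediate
8 | 9β-hydroxy-9α-(trimethylsilylmethyl)-4,8α,10β-trimethyloctal-4-en-3-one | O=C1CC[C@@]2(C)C(=C1C)CC[C@@H](C)[C@@]2(O)C[Si](C)(C)C | intermediate
9 | 4,8α,10β-trimethyl-9-methylideneoctal-4-en-3-one | O=C1CC[C@@]2(C)C(=C1C)CC[C@@H](C)C2=C | intermediate
10 | lithium 3-en-3-olate, 5α-H, 4-methyl, 9-methylidene | [Li+].[O-]C=1CC[C@@]2(C)[C@@H](CC[C@@H](C)C2=C)C=1C | intermediate
11 | 5α,8βH-drim-9(11)-en-3-one | O=C1CC[C@@]2(C)[C@@H](CC[C@@H](C)C2=C)C1(C)C | intermediate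
12 | 5α,8βH-drim-9(11)-en-3β-ol (in the flask as its aluminium alkoxide) | O[C@H]1CC[C@@]2(C)[C@@H](CC[C@@H](C)C2=C)C1(C)C | intermediate
13 | 5α,8βH-drim-9(11)-en-3β-yl acetate | CC(=O)O[C@H]1CC[C@@]2(C)[C@@H](CC[C@@H](C)C2=C)C1(C)C | intermediate
14 | 9α,11-epoxy-5α,8βH-driman-3β-yl acetate | CC(=O)O[C@H]1CC[C@@]2(C)[C@@H](CC[C@@H](C)[C@]23CO3)C1(C)C | intermediate
15 | 4-(bromomethyl)furan-2(5H)-one | BrCC1=CC(=O)OC1 | starting material
16 | 9α-hydroxy-11-iodo-5α,8βH-driman-3β-yl acetate | CC(=O)O[C@H]1CC[C@@]2(C)[C@@H](CC[C@@H](C)[C@]2(O)CI)C1(C)C | intermediate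
17 | 3β-acetoxy-9α-hydroxy-8βH-labd-13-en-16,15-olide (CNP0578261.2) | CC(=O)O[C@H]1CC[C@@]2(C)[C@@H](CC[C@@H](C)[C@]2(O)CCC2=CC(=O)OC2)C1(C)C | target

## Count and risks
Total step count: 7. Longest linear sequence: 7 (1/2 → 17).

**Step 7 (new coupling).**
- Risk: homocoupling of the allyl partner, direct reduction of 15 by Mn, or β-hydroxy elimination back to 13 may win.
- Fallback: known chemistry that sets out from 14 and comes back at 17.
- 3-(Bromomethyl)furan and Mg (THF, 0 °C) give (furan-3-ylmethyl)magnesium bromide F5.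
- With CuI (10 mol%) at −30 °C, this reagent opens 14 at C11 to 3β-acetoxy-15,16-epoxylabda-13(16),14-dien-9α-ol F6.
- Photo-oxygenation (O2, tetraphenylporphyrin, hν, iPr2NEt, CH2Cl2, −78 °C) gives regioselectively 3β-acetoxy-9α,16-dihydroxylabd-13-en-16,15-olide F7.
- NaBH4 (EtOH, 0 °C) reduces the masked aldehyde of this compound, and lactonisation then gives 17.

**Step 3 (masked Peterson olefination).**
- Risk: incomplete or unselective enolisation, or failure of the addition at the hindered C9, would leave 6 or give attack at C3.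
- Fallback: sets out from 6 and comes back at 9, and replaces the transient mask by a covalent one.
- Ethane-1,2-dithiol and BF3·OEt2 (AcOH, rt) thioketalise only the accessible conjugated carbonyl, to give 3,3-(ethylenedithio)-4,8α,10β-trimethyloctal-4-en-9-one F3.
- With no second carbonyl left, C9 is methylenated under forcing Wittig conditions (Ph3PCH3Br, KOtBu, toluene, 90 °C) to 3,3-(ethylenedithio)-4,8α,10β-trimethyl-9-methylideneoctal-4-ene F4.
- MeI, CaCO3, aq MeCN, 60 °C removes the dithiolane and gives 9.

**Step 2 (ring expansion).**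
- Risk: migration of C10 instead of C7, spiro-epoxide formation, or losses in handling diazoethane.
- Fallback: sets out from 4 and comes back at 6, and separates ring growth from methyl introduction.
- Commercial ethyl diazoacetate with BF3·OEt2 (Et2O, 0 °C) inserts with migration of the methylene carbon, to give ethyl 4,10β-dimethyl-3,9-dioxooctal-4-ene-8-carboxylate F1.
- The doubly activated C8 is methylated (K2CO3, MeI, acetone) to ethyl 4,8,10β-trimethyl-3,9-dioxooctal-4-ene-8-carboxylate F2.
- Krapcho dealkoxycarbonylation (LiCl, wet DMSO, 150 °C) followed by DBU equilibration gives 6.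

## Further compounds
F1 | step 2 | ethyl 4,10β-dimethyl-3,9-dioxooctal-4-ene-8-carboxylate (C8 epimers and enol) | O=C1CC[C@@]2(C)C(=C1C)CCC(C(=O)OCC)C2=O
F2 | step 2 | ethyl 4,8,10β-trimethyl-3,9-dioxooctal-4-ene-8-carboxylate (C8 configuration of no consequence) | O=C1CC[C@@]2(C)C(=C1C)CCC(C)(C(=O)OCC)C2=O
F3 | step 3 | 3,3-(ethylenedithio)-4,8α,10β-trimethyloctal-4-en-9-one | C13(SCCS3)CC[C@@]2(C)C(=C1C)CC[C@@H](C)C2=O
F4 | step 3 | 3,3-(ethylenedithio)-4,8α,10β-trimethyl-9-methylideneoctal-4-ene | C13(SCCS3)CC[C@@]2(C)C(=C1C)CC[C@@H](C)C2=C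
F5 | step 7 | (furan-3-ylmethyl)magnesium bromide | Br[Mg]Cc1ccoc1
F6 | step 7 | 3β-acetoxy-15,16-epoxylabda-13(16),14-dien-9α-ol | CC(=O)O[C@H]1CC[C@@]2(C)[C@@H](CC[C@@H](C)[C@]2(O)CCc2ccoc2)C1(C)C
F7 | step 7 | 3β-acetoxy-9α,16-dihydroxylabd-13-en-16,15-olide (C16 epimers) | CC(=O)O[C@H]1CC[C@@]2(C)[C@@H](CC[C@@H](C)[C@]2(O)CCC2=CC(=O)OC2O)C1(C)C
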